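The amounts first: the flask held one charge of substrate, 0.073 M, twice the beta charge, and I handed it over to be read at 12 min.

- beta: substrate 0.036 M; run made earlier
- flask: substrate 0.073 M; time 12 min

beta run (percent of the substrate charged)

| time / s | target / % | substrate / % | homo dimer / % |
|---|---|---|---|
| 10.0 | 5 | 94 | 0 |
| 12.0 | 5 | 95 | 1 |
| 20.0 | 8 | 91 | 4 |
| 30.0 | 10 | 87 | 3 |
| 50.0 | 13 | 80 | 5 |
| 80.0 | 22 | 72 | 7 |

(standard deviation of a reading: 1.5 percentage points)

- in percentages every species weighs as the substrate in it: one homo dimer counts as two
- the analysis behind the earlier runs scatters by 1.5 percentage points, standard deviation

* target present at 12 min, in percent of the substrate charged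
* substrate present at 12 min, in percent of the substrate charged
* homo dimer present at 12 min, in percent of the substrate charged

In the beta run, substrate stood at 72% of the charge at 80.0 s, a reading with its scatter. From it I took my substrate clock, the time in which the fraction of the charge still present as substrate halves if its loss stays first order (a pseudo-first-order half-life): 2.81 min. My note for the bench said that the flask would run through 4.27 such half-lives, so about 5.20% of the charge should remain as substrate. It also said that the clock is shorter than the time to the reading, and that it reckons substrate, not target.

The forecast gave 67% target, 8% substrate and 25% homo dimer, a higher substrate figure than mine, and it warned of “a nine-fold extrapolation in time”.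

The flask gave 18.9% target, 7.29% substrate and 21.7% homo dimer.

    substrate ⇌ target + by-product (K = 0.460 M, k = 0.00350 s⁻¹)
    target → over-reaction product (k = 0.00280 s⁻¹)
    2 substrate → homo dimer (k = 0.0140 M⁻¹ s⁻¹)

Against my 5.20%, the flask's substrate stood at 7.29%, but its target did not keep pace with that loss. At 2.42 min, inside the first clock, target was made 2.09 times as fast as it was used up; after 4.27 clocks that ratio was 0.342, and over-reaction product stood at 52.1%. For the neighbour flask charged at 0.18 M, the clock, which takes no account of the charge, again gives 5.20% at 12.0 min; that flask held 6.18% substrate.

(Readings and results are calculated with made-up constants.)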